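**Retrosynthetic overview**
1. Target 20 ⇐ enyne 19 (semihydrogenation) ⇐ 6α-acetoxy-7-ketone 18 ⇐ decalin enone 15; C5, C6 and C7 come from enone reduction/enolate hydroxylation and ketone reduction.
2. Key disconnection: the cyclohexenone ring B of 15 ⇐ cyclopentenone 1,3-diketone 13 by a reductive 1,2-acyl-shift ring expansion (five → six), which creates the C8 carbinol and the C9 stereocentre.
3. 13 ⇐ 2-acetyl enone 10 + (Z)-enynyl bromide 12 (quaternary C9, side chain trans to the angular methyl); 10 ⇐ hydrindenone 8 + acetyl donor 9.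
4. 8 ⇐ (R)-allyl ketone 6 (Wacker oxidation, aldol condensation) ⇐ enol carbonate 5 by Pd-catalysed asymmetric decarboxylative allylation (sets C10) ⇐ 2-methylcyclohexanone 1.
5. Ring order: ring A is the purchased cyclohexanone; ring B is closed first as a five-membered enone and then enlarged to the six-membered ring.

Assumption: the SMILES is read as (5S,6R,7S,8S,9R,10S)-6α-acetoxy-7β,8α-dihydroxylabda-12Z,14-diene (labdane numbering C1–C20 is used for positions below), and every building block that puts two or more carbons into the skeleton is counted as a starting material.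

**Route**

Step 1
Reactants: 1 2-methylcyclohexanone
Product: 3 2,2,6-trimethylcyclohexanone, via 2,6-dimethylcyclohexanone 2 (not isolated)
Conditions: LiN(i-Pr)2 (1.05 equiv), THF, −78 °C; MeI; then LiN(i-Pr)2 (1.1 equiv), −78 °C; MeI, −78 → 23 °C
Reagents that add atoms: iodomethane, CI
Why: Sequential enolate alkylation: kinetic deprotonation at the CH2 α-carbon and methylation give 2, and a second deprotonation/methylation of 2 (or of any 2,2-dimethyl isomer formed by enolate exchange) converges on 3, whose stereocentre is erased in the next step.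

Step 2
Reactants: 3 2,2,6-trimethylcyclohexanone; 4 allyl chloroformate
Product: 5 allyl 2,6,6-trimethylcyclohex-1-en-1-yl carbonate
Conditions: LiN(SiMe3)2, THF, 0 °C; then 4, −78 → 23 °C
Reagents that add atoms: none
Why: Ketone 3 has a single enolisable position, so O-acylation of its lithium enolate by the chloroformate gives one enol carbonate.

Step 3
Reactants: 5 allyl 2,6,6-trimethylcyclohex-1-en-1-yl carbonate
Product: 6 (2R)-2-allyl-2,6,6-trimethylcyclohexan-1-one
Conditions: Pd2(dba)3 (2.5 mol %), (R)-t-Bu-PHOX (6.25 mol %), THF, 25 °C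
Reagents that add atoms: none
Why: Pd-catalysed decarboxylative asymmetric allylic alkylation (Tsuji allylation): zerovalent palladium ionises the enol carbonate, CO2 is lost and the enolate/π-allyl pair recombines on the enolate face chosen by the (R)-phosphinooxazoline, setting the quaternary C10 as R in 6 (about 90% ee, raised to enantiopurity by recrystallisation of a later solid intermediate).

Step 4
Reactants: 6 (2R)-2-allyl-2,6,6-trimethylcyclohexan-1-one
Product: 7 (6R)-2,2,6-trimethyl-6-(2-oxopropyl)cyclohexan-1-one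
Conditions: PdCl2 (10 mol %), Cu(OAc)2·H2O (20 mol %), O2 (1 atm), DMA/H2O 7:1, 23 °C
Reagents that add atoms: water, O (O2 is the terminal oxidant)
Why: Tsuji–Wacker oxidation converts the terminal alkene into the methyl ketone with Markovnikov selectivity and does not touch the quaternary centre.

Step 5
Reactants: 7 (6R)-2,2,6-trimethyl-6-(2-oxopropyl)cyclohexan-1-one
Product: 8 (7aR)-4,4,7a-trimethyl-1,4,5,6,7,7a-hexahydro-2H-inden-2-one
Conditions: KOH (powdered, 0.5 equiv), xylenes, 110 °C, Dean–Stark
Reagents that add atoms: none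
Why: Intramolecular aldol condensation of the methyl ketone onto the ring ketone followed by dehydration closes ring B as a cyclopentenone (C5=C6), the only ring size open to this 1,4-diketone.

Step 6
Reactants: 8 (7aR)-4,4,7a-trimethyl-1,4,5,6,7,7a-hexahydro-2H-inden-2-one; 9 N-methoxy-N-methylacetamide
Product: 10 (7aR)-1-acetyl-4,4,7a-trimethyl-1,4,5,6,7,7a-hexahydro-2H-inden-2-one
Conditions: LiN(i-Pr)2 (1.1 equiv), THF, −78 °C; then 9, −78 → 0 °C; aq NH4Cl
Reagents that add atoms: none
Why: The enone has enolisable hydrogens only at C9 (both γ-carbons are quaternary), so one lithium enolate forms and its Claisen-type C-acylation by the Weinreb amide (stable chelated adduct, no over-addition) gives the β-diketone as an epimer/enol mixture.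

Step 7
Reactants: 11 (2Z)-3-methylpent-2-en-4-yn-1-ol
Product: 12 (3Z)-5-bromo-3-methylpent-3-en-1-yne
Conditions: PBr3 (0.4 equiv), pyridine (cat.), Et2O, −10 °C
Reagents that add atoms: phosphorus tribromide, BrP(Br)Br
Why: Bromination of the primary allylic alcohol with PBr3 at low temperature proceeds without allylic transposition and keeps the Z geometry.

Step 8
Reactants: 10 (7aR)-1-acetyl-4,4,7a-trimethyl-1,4,5,6,7,7a-hexahydro-2H-inden-2-one; 12 (3Z)-5-bromo-3-methylpent-3-en-1-yne
Product: 13 (1S,7aS)-1-acetyl-4,4,7a-trimethyl-1-[(2Z)-3-methylpent-2-en-4-yn-1-yl]-1,4,5,6,7,7a-hexahydro-2H-inden-2-one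
Conditions: K2CO3 (2 equiv), acetone, 23 °C
Reagents that add atoms: none
Why: SN2 C-alkylation of the soft β-diketone enolate by the primary allylic bromide, with the electrophile approaching anti to the axial angular methyl so that the quaternary C9 carries the side chain trans and the acetyl group cis to that methyl (1S).

Step 9
Reactants: 13 (1S,7aS)-1-acetyl-4,4,7a-trimethyl-1-[(2Z)-3-methylpent-2-en-4-yn-1-yl]-1,4,5,6,7,7a-hexahydro-2H-inden-2-one
Product: 15 (3S,4R,4aR)-3-hydroxy-3,4a,8,8-tetramethyl-4-[(2Z)-3-methylpent-2-en-4-yn-1-yl]-4,4a,5,6,7,8-hexahydronaphthalen-2(3H)-one, via cyclopropane-1,2-diolate 14 (not isolated)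
Conditions: SmI2 (2.2 equiv), THF, −78 °C, 20 min; then AcOH/H2O, −78 → 23 °C
Reagents that add atoms: none
Why: Proposed new method: a one-pot samarium-mediated reductive ring expansion (net 1,2-shift of the C7 acyl carbon from C9 to the acetyl carbon C8 with uptake of two electrons and two protons) in which SmI2 couples the chelated 1,3-diketone (ketyl–carbonyl, pinacol-type) to the cis-cyclopropane-1,2-diolate 14, whose three-membered ring lies on the face of the angular methyl where the acetyl group sat and whose two oxygens are held exo by trivalent samarium with the methyl endo, fixing C8 as 8α-OH/8β-CH3, after which acetic acid protonates the non-oxygenated cyclopropane carbon C9 with retention while the internal C7–C9 bond breaks (steered by formation of the conjugated enone and release of bicyclo[3.1.0] strain), leaving the side chain equatorial (9R) in the six-membered α-ketol; the closest known reaction types are the SmI2 pinacol cyclisation of 1,3-diketones to cis-cyclopropane-1,2-diols, the acid-induced cyclopropane-1,2-diol → α-ketol rearrangement of Clemmensen reductions of 1,3-diketones (retentive acid opening of cyclopropanols) and the Dowd–Beckwith 1,2-acyl-shift ring expansion.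

Step 10
Reactants: 15 (3S,4R,4aR)-3-hydroxy-3,4a,8,8-tetramethyl-4-[(2Z)-3-methylpent-2-en-4-yn-1-yl]-4,4a,5,6,7,8-hexahydronaphthalen-2(3H)-one
Product: 17 (1R,3S,4R,4aS,8aS)-1,3-dihydroxy-3,4a,8,8-tetramethyl-4-[(2Z)-3-methylpent-2-en-4-yn-1-yl]-3,4,4a,5,6,7,8,8a-octahydronaphthalen-2(1H)-one, via lithium enolate 16 (not isolated)
Conditions: LiN(SiMe3)2 (2.1 equiv), THF, −78 °C; Li (2.5 equiv), NH3(l)/THF, t-BuOH (1 equiv), −78 °C; NH3 removed; 2-(benzenesulfonyl)-3-phenyloxaziridine, THF, −78 °C; aq NH4Cl
Reagents that add atoms: 2-(benzenesulfonyl)-3-phenyloxaziridine, O=S(=O)(c1ccccc1)N1OC1c1ccccc1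
Why: Birch-type dissolving-metal reduction of the enone (the tertiary alcohol and the terminal alkyne are first converted to their lithium salts and so resist reduction) protonates C5 axially to give the trans-decalin (5α-H) and the regiodefined C6 enolate 16, which the oxaziridine hydroxylates (Davis oxidation) from the α-face because the β-face is blocked by the syn-axial C4 and C10 methyls, giving the equatorial 6α-OH.

Step 11
Reactants: 17 (1R,3S,4R,4aS,8aS)-1,3-dihydroxy-3,4a,8,8-tetramethyl-4-[(2Z)-3-methylpent-2-en-4-yn-1-yl]-3,4,4a,5,6,7,8,8a-octahydronaphthalen-2(1H)-one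
Product: 18 (1R,3S,4R,4aS,8aS)-3-hydroxy-3,4a,8,8-tetramethyl-4-[(2Z)-3-methylpent-2-en-4-yn-1-yl]-2-oxodecahydronaphthalen-1-yl acetate
Conditions: Ac2O, pyridine, DMAP (cat.), CH2Cl2, 0 → 23 °C
Reagents that add atoms: acetic anhydride, CC(=O)OC(C)=O
Why: DMAP-catalysed acylation takes the secondary 6α-OH only, the hindered tertiary 8-OH being inert under these conditions, and the equatorial C6 configuration is the thermodynamic one.

Step 12
Reactants: 18 (1R,3S,4R,4aS,8aS)-3-hydroxy-3,4a,8,8-tetramethyl-4-[(2Z)-3-methylpent-2-en-4-yn-1-yl]-2-oxodecahydronaphthalen-1-yl acetate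
Product: 19 (1R,2S,3S,4R,4aS,8aS)-2,3-dihydroxy-3,4a,8,8-tetramethyl-4-[(2Z)-3-methylpent-2-en-4-yn-1-yl]decahydronaphthalen-1-yl acetate
Conditions: NaBH4, CeCl3·7H2O, MeOH, −78 °C; aq NH4Cl
Reagents that add atoms: none
Why: Luche-type borohydride reduction delivers hydride axially from the α-face (the β-face is shielded by the axial 8β-methyl) to give the equatorial 7β-alcohol, and the low temperature suppresses 6→7 acetyl migration.

Step 13
Reactants: 19 (1R,2S,3S,4R,4aS,8aS)-2,3-dihydroxy-3,4a,8,8-tetramethyl-4-[(2Z)-3-methylpent-2-en-4-yn-1-yl]decahydronaphthalen-1-yl acetate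
Product: 20 (1R,2S,3S,4R,4aS,8aS)-2,3-dihydroxy-3,4a,8,8-tetramethyl-4-[(2Z)-3-methylpenta-2,4-dien-1-yl]decahydronaphthalen-1-yl acetate
Conditions: H2 (1 atm), Pd/CaCO3 poisoned with Pb(OAc)2 (Lindlar catalyst), quinoline, EtOAc, 0 °C
Reagents that add atoms: none
Why: Lindlar semihydrogenation reduces the terminal alkyne to the vinyl group and stops there, leaving the trisubstituted Z-alkene untouched and giving the 12Z,14-diene.

**Compound list**

1 | 2-methylcyclohexanone (racemic) | CC1CCCCC1=O | starting material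
2 | 2,6-dimethylcyclohexanone (cis/trans mixture, not isolated) | CC1CCCC(C)C1=O | intermediate
3 | 2,2,6-trimethylcyclohexanone (racemic) | CC1CCCC(C)(C)C1=O | intermediate
4 | allyl chloroformate | C=CCOC(Cl)=O | starting material
5 | allyl 2,6,6-trimethylcyclohex-1-en-1-yl carbonate | C=CCOC(=O)OC1=C(C)CCCC1(C)C | intermediate
6 | (2R)-2-allyl-2,6,6-trimethylcyclohexan-1-one | C=CC[C@@]1(C)CCCC(C)(C)C1=O | intermediate
7 | (6R)-2,2,6-trimethyl-6-(2-oxopropyl)cyclohexan-1-one | CC(=O)C[C@@]1(C)CCCC(C)(C)C1=O | intermediate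
8 | (7aR)-4,4,7a-trimethyl-1,4,5,6,7,7a-hexahydro-2H-inden-2-one | O=C1C=C2C(C)(C)CCC[C@]2(C)C1 | intermediate
9 | N-methoxy-N-methylacetamide | CON(C)C(C)=O | starting material
10 | (7aR)-1-acetyl-4,4,7a-trimethyl-1,4,5,6,7,7a-hexahydro-2H-inden-2-one (C1 epimers and enol tautomers) | CC(=O)C1C(=O)C=C2C(C)(C)CCC[C@]12C | intermediate
11 | (2Z)-3-methylpent-2-en-4-yn-1-ol | OC/C=C(C)\C#C | starting material
12 | (3Z)-5-bromo-3-methylpent-3-en-1-yne | BrC/C=C(C)\C#C | intermediate
13 | (1S,7aS)-1-acetyl-4,4,7a-trimethyl-1-[(2Z)-3-methylpent-2-en-4-yn-1-yl]-1,4,5,6,7,7a-hexahydro-2H-inden-2-one (acetyl cis, side chain trans to the angular methyl) | CC(=O)[C@@]1(C/C=C(C)\C#C)C(=O)C=C2C(C)(C)CCC[C@]12C | intermediate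
14 | tricyclic cis-cyclopropane-1,2-diol from C7–C8 closure on the face of the angular methyl (7-OH and 8-OH cis and exo, 8-CH3 endo; present as its trivalent-samarium diolate, drawn as the free diol, not isolated) | C[C@]1(O)[C@@]2(C/C=C(C)\C#C)[C@]1(O)C=C3C(C)(C)CCC[C@]23C | intermediate
15 | (3S,4R,4aR)-3-hydroxy-3,4a,8,8-tetramethyl-4-[(2Z)-3-methylpent-2-en-4-yn-1-yl]-4,4a,5,6,7,8-hexahydronaphthalen-2(3H)-one (labdane: 5-en-7-one, 8α-OH, 8β-CH3, 9β side chain) | C#C/C(C)=C\C[C@H]1[C@](C)(O)C(=O)C=C2C(C)(C)CCC[C@@]21C | intermediate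
16 | C6 lithium enolate of the 5α-H 7-ketone, as the trilithium salt (8-alkoxide, acetylide; not isolated) | [Li+].[Li+].[Li+].[C-]#C/C(C)=C\C[C@H]1[C@](C)([O-])C([O-])=C[C@H]2C(C)(C)CCC[C@@]21C | intermediate
17 | (1R,3S,4R,4aS,8aS)-1,3-dihydroxy-3,4a,8,8-tetramethyl-4-[(2Z)-3-methylpent-2-en-4-yn-1-yl]-3,4,4a,5,6,7,8,8a-octahydronaphthalen-2(1H)-one (6α-OH, 7-one, 8α-OH) | C#C/C(C)=C\C[C@H]1[C@](C)(O)C(=O)[C@H](O)[C@H]2C(C)(C)CCC[C@@]21C | intermediate
18 | (1R,3S,4R,4aS,8aS)-3-hydroxy-3,4a,8,8-tetramethyl-4-[(2Z)-3-methylpent-2-en-4-yn-1-yl]-2-oxodecahydronaphthalen-1-yl acetate | C#C/C(C)=C\C[C@H]1[C@](C)(O)C(=O)[C@H](OC(C)=O)[C@H]2C(C)(C)CCC[C@@]21C | intermediate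
19 | (1R,2S,3S,4R,4aS,8aS)-2,3-dihydroxy-3,4a,8,8-tetramethyl-4-[(2Z)-3-methylpent-2-en-4-yn-1-yl]decahydronaphthalen-1-yl acetate | C#C/C(C)=C\C[C@H]1[C@](C)(O)[C@@H](O)[C@H](OC(C)=O)[C@H]2C(C)(C)CCC[C@@]21C | intermediate
20 | (1R,2S,3S,4R,4aS,8aS)-2,3-dihydroxy-3,4a,8,8-tetramethyl-4-[(2Z)-3-methylpenta-2,4-dien-1-yl]decahydronaphthalen-1-yl acetate (CNP0138393.1) | C=C/C(C)=C\C[C@H]1[C@](C)(O)[C@@H](O)[C@H](OC(C)=O)[C@H]2C(C)(C)CCC[C@@]21C | target

**Step count and risks**

Total step count: 13. Longest linear sequence: 12 steps (steps 1–6 and 8–13, from 1).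

The three steps most likely to fail:

Step 9 (the proposed new ring expansion). Risks are over-reduction or dimerisation of the enone, a diol with the wrong C8 geometry, and opening of the cyclopropane in the wrong direction. The fallback sets out from 13 and comes back at 15, using known chemistry in two separate operations through an isolated intermediate. Reductive acetylation of the 1,3-diketone (Zn dust, Ac2O, dry HCl, Et2O, 0 °C, the known zinc-mediated reductive coupling of 1,3-diketones in acetic anhydride) gives the cyclopropane-1,2-diyl diacetate F1, which is purified. Acid methanolysis (HCl, MeOH, 0 → 23 °C) then frees the diol, which undergoes the known acid-induced cyclopropanediol → α-ketol opening to 15. C–C bond formation and C–C bond cleavage are thus tuned separately.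

Step 10 (dissolving-metal reduction with enolate hydroxylation in the presence of the enyne). The fallback sets out from 15 and comes back at 17 and replaces solvated electrons by hydrogen-atom transfer. A Mukaiyama–Magnus reductive α-hydroxylation of the enone (Mn(dpm)3 cat., PhSiH3, O2, i-PrOH/CH2Cl2, 0 °C; then P(OEt)3) puts H on C5 and oxygen on C6 in one operation under neutral conditions. It forms no compound of its own.

Step 8 (C-alkylation next to the quaternary C10, where O-alkylation may compete). The fallback sets out from 10 and comes back at 13 and builds the side chain on a small allyl group. Tsuji–Trost allylation of 10 (allyl methyl carbonate, Pd(PPh3)4, THF, 23 °C), which tolerates congested quaternary centres and again enters anti to the angular methyl, gives (1S,7aS)-1-acetyl-1-allyl-4,4,7a-trimethyl-1,4,5,6,7,7a-hexahydro-2H-inden-2-one F2. Selective ozonolysis of the terminal vinyl group (O3, CH2Cl2/MeOH, −78 °C; Me2S) gives the aldehyde F3. Stork–Zhao olefination (Ph3P=C(I)CH3 from (1-iodoethyl)triphenylphosphonium iodide and NaN(SiMe3)2, THF, −78 °C) gives the (Z)-iodoalkene F4. Negishi coupling with ethynylzinc bromide (Pd(PPh3)4, THF, 23 °C) then gives 13 with retention of the alkene geometry.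

**Further compounds**

F1 | step 9 | diacetate of cyclopropane-1,2-diol 14 (tricyclic cis-cyclopropane-1,2-diyl diacetate) | C[C@]1(OC(C)=O)[C@@]2(C/C=C(C)\C#C)[C@]1(OC(C)=O)C=C3C(C)(C)CCC[C@]23C
F0 | step 10 | none | none
F2 | step 8 | (1S,7aS)-1-acetyl-1-allyl-4,4,7a-trimethyl-1,4,5,6,7,7a-hexahydro-2H-inden-2-one | CC(=O)[C@@]1(CC=C)C(=O)C=C2C(C)(C)CCC[C@]12C
F3 | step 8 | 2-[(1S,7aS)-1-acetyl-4,4,7a-trimethyl-2-oxo-2,4,5,6,7,7a-hexahydro-1H-inden-1-yl]acetaldehyde | CC(=O)[C@@]1(CC=O)C(=O)C=C2C(C)(C)CCC[C@]12C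
F4 | step 8 | (1S,7aS)-1-acetyl-1-[(2Z)-3-iodobut-2-en-1-yl]-4,4,7a-trimethyl-1,4,5,6,7,7a-hexahydro-2H-inden-2-one | CC(=O)[C@@]1(C/C=C(C)\I)C(=O)C=C2C(C)(C)CCC[C@]12C
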